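**Retrosynthetic overview**

1. The target is a tridepside: ring A (3,4-dihydroxy-6-methoxy-2-methylbenzoyl) is esterified to the C4 oxygen of ring B, and ring B to the C4 oxygen of ring C, both 2-hydroxy-6-methylbenzoate units. No ring is formed in the route; all three benzene rings are bought.
2. Key disconnection: the C2–O bonds of rings B and C. In each of these rings the ester carbonyl sits on C1, a methyl group on C6 and the hydroxyl on C2, so the bis-deoxy tridepside 19 has exactly one C–H (C2–H) ortho to each directing carbonyl. Ring A (C2 methyl, C6 methoxy) has none.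
3. Compound 19 is cut at its two aryl ester bonds into the ring A acid 11 (catechol masked as diacetate) and two molecules of one building block, 4-nitrobenzyl 4-hydroxy-2-methylbenzoate 13, joined in the order A + B, then AB + C.
4. Acid 11 comes from 4-methoxy-2-methylphenol: ortho-formylation and Dakin oxidation install the C4 oxygen, then formylation para to that oxygen and oxidation give the C1 carboxyl.
5. End game: removal of the two acetates, then hydrogenolytic loss of the nitrobenzyl ester.

Key step: step 11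

Remark on the chemistry: the ring C carboxyl is carried as a 4-nitrobenzyl ester because a plain benzyl ester would be open to acidolysis in the hot TFA/TFAA medium of step 11; it is still removed by hydrogenation over Pd/C. The target has no stereocentre.

**Route**

Step 1
Reactants: 1 4-methoxy-2-methylphenol
Product: 2 2-hydroxy-5-methoxy-3-methylbenzaldehyde
Conditions: MgCl2, Et3N, (CH2O)n, MeCN, reflux; then 1 M HCl
Reagents that add atoms: paraformaldehyde (formaldehyde), C=O
Why: Magnesium phenoxide-directed ortho-formylation (Casnati–Skattebøl reaction) can only occur at the single free position ortho to the hydroxyl, since the other ortho position carries the methyl group and the para position the methoxy group.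

Step 2
Reactants: 2 2-hydroxy-5-methoxy-3-methylbenzaldehyde
Product: 4 5-methoxy-3-methylbenzene-1,2-diol, via aryl formate 3 (not isolated)
Conditions: 30% H2O2, NaOH, H2O/THF, 0 °C→rt, N2; then HCl
Reagents that add atoms: hydrogen peroxide, OO
Why: Dakin oxidation, in which the hydroperoxide adduct of the electron-rich ortho-hydroxybenzaldehyde undergoes aryl migration to formate 3, which the alkali hydrolyses in the flask to the catechol.

Step 3
Reactants: 4 5-methoxy-3-methylbenzene-1,2-diol
Product: 5 1,2-bis(benzyloxy)-5-methoxy-3-methylbenzene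
Conditions: BnBr, K2CO3, DMF, 60 °C, N2
Reagents that add atoms: benzyl bromide, BrCc1ccccc1
Why: Williamson etherification of both phenoxides gives benzyl ethers that keep the ring electron-rich for the coming electrophilic substitution and are later removed by hydrogenolysis.

Step 4
Reactants: 5 1,2-bis(benzyloxy)-5-methoxy-3-methylbenzene
Product: 7 3,4-bis(benzyloxy)-6-methoxy-2-methylbenzaldehyde, via iminium chloride 6 (not isolated)
Conditions: POCl3, DMF, 0→70 °C; then H2O
Reagents that add atoms: N,N-dimethylformamide, CN(C)C=O; water, O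
Why: Vilsmeier–Haack formylation should attack C4 of 5, which is para to the unhindered C1 benzyloxy group and ortho to the C5 methoxy group, whereas the rival C6 lies between two alkoxy groups (the same preference 3,5-dimethoxytoluene shows for its methyl-flanked position), and water then hydrolyses iminium salt 6.

Step 5
Reactants: 7 3,4-bis(benzyloxy)-6-methoxy-2-methylbenzaldehyde
Product: 8 3,4-bis(benzyloxy)-6-methoxy-2-methylbenzoic acid
Conditions: NaClO2, NaH2PO4, 2-methyl-2-butene, t-BuOH/H2O, rt
Reagents that add atoms: sodium chlorite, [Na+].[O-]Cl=O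
Why: Pinnick oxidation converts the hindered aryl aldehyde to the acid under mildly acidic conditions, and 2-methyl-2-butene traps the hypochlorous acid that would otherwise chlorinate the electron-rich ring.

Step 6
Reactants: 8 3,4-bis(benzyloxy)-6-methoxy-2-methylbenzoic acid
Product: 11 3,4-diacetoxy-6-methoxy-2-methylbenzoic acid, via dihydroxy acid 9 (not isolated), via mixed acetic anhydride 10 (not isolated)
Conditions: H2 (1 atm), 10% Pd/C, EtOAc, rt; filter; then Ac2O, pyridine, 0 °C→rt; then H2O
Reagents that add atoms: acetic anhydride, CC(=O)OC(C)=O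
Why: Hydrogenolysis of the two benzyl ethers is followed, without isolating the air-sensitive catechol acid 9, by O-acetylation, and water cleaves mixed anhydride 10 but not the aryl acetates, which make ring A electron-poor for step 11.

Step 7
Reactants: 12 4-hydroxy-2-methylbenzoic acid
Product: 13 4-nitrobenzyl 4-hydroxy-2-methylbenzoate
Conditions: 4-nitrobenzyl bromide, KHCO3, DMF, rt→40 °C
Reagents that add atoms: 4-nitrobenzyl bromide, O=[N+]([O-])c1ccc(CBr)cc1
Why: Chemoselective carboxylate O-alkylation, since KHCO3 deprotonates only the carboxylic acid and leaves the phenol free, and the nitro group makes the benzylic ester resistant to the acid of step 11.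

Step 8
Reactants: 11 3,4-diacetoxy-6-methoxy-2-methylbenzoic acid; 13 4-nitrobenzyl 4-hydroxy-2-methylbenzoate
Product: 15 4-nitrobenzyl 4-[(3,4-diacetoxy-6-methoxy-2-methylbenzoyl)oxy]-2-methylbenzoate, via mixed trifluoroacetic anhydride 14 (not isolated)
Conditions: (CF3CO)2O, toluene, rt
Reagents that add atoms: none
Why: Trifluoroacetic anhydride-mediated depside esterification, in which the 2,6-disubstituted acid gives mixed anhydride 14 that ionises, helped by the ortho methoxy group, to an acylium ion small enough to acylate the phenol of 13 despite the two ortho substituents.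

Step 9
Reactants: 15 4-nitrobenzyl 4-[(3,4-diacetoxy-6-methoxy-2-methylbenzoyl)oxy]-2-methylbenzoate
Product: 17 4-[(3,4-diacetoxy-6-methoxy-2-methylbenzoyl)oxy]-2-methylbenzoic acid, via 4-aminobenzyl ester 16 (not isolated)
Conditions: H2 (1 atm), 10% Pd/C, EtOAc, rt; then 1 M HCl wash
Reagents that add atoms: none
Why: Catalytic hydrogenation reduces the nitro group and then cleaves the benzylic C–O bond of 4-aminobenzyl ester 16 (hydrogenolysis), leaving the aryl acetates and the aryl benzoate untouched.

Step 10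
Reactants: 17 4-[(3,4-diacetoxy-6-methoxy-2-methylbenzoyl)oxy]-2-methylbenzoic acid; 13 4-nitrobenzyl 4-hydroxy-2-methylbenzoate
Product: 19 4-nitrobenzyl 4-[[4-[(3,4-diacetoxy-6-methoxy-2-methylbenzoyl)oxy]-2-methylbenzoyl]oxy]-2-methylbenzoate, via acid chloride 18 (not isolated)
Conditions: (COCl)2, cat. DMF, CH2Cl2, 0 °C→rt; evaporate; then 13, Et3N, CH2Cl2, 0 °C→rt
Reagents that add atoms: none
Why: Acylation of the phenol by the acid chloride (Schotten–Baumann-type esterification in an organic medium) runs without a nucleophilic catalyst, so the aryl acetates of ring A are not transferred to the phenol.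

Step 11
Reactants: 19 4-nitrobenzyl 4-[[4-[(3,4-diacetoxy-6-methoxy-2-methylbenzoyl)oxy]-2-methylbenzoyl]oxy]-2-methylbenzoate
Product: 21 4-nitrobenzyl 4-[[4-[(3,4-diacetoxy-6-methoxy-2-methylbenzoyl)oxy]-2-hydroxy-6-methylbenzoyl]oxy]-2-hydroxy-6-methylbenzoate, via bis(trifluoroacetate) 20 (not isolated)
Conditions: [RuCl2(p-cymene)]2 (5 mol%), PhI(OCOCF3)2 (3 equiv), TFA/TFAA, ClCH2CH2Cl, 80 °C; then H2O/THF, rt
Reagents that add atoms: [bis(trifluoroacetoxy)iodo]benzene, O=C(OI(OC(=O)C(F)(F)F)c1ccccc1)C(F)(F)F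
Why: In TFA/TFAA the chloride ligands are exchanged for trifluoroacetate, the carbonyl oxygen of the ring B–ring C ester (on C1 of ring B) and that of the nitrobenzyl ester (on C1 of ring C) each bind divalent ruthenium, carboxylate-assisted deprotonative metalation of the neighbouring C2–H bond gives a five-membered ruthenacycle, PhI(OCOCF3)2 oxidises it to tetravalent ruthenium, and C–O reductive elimination releases the aryl trifluoroacetate, which water cleaves to the hydrogen-bonded phenol. This is the known ruthenium-catalysed, ester-directed ortho C–H oxygenation of benzoates (established for alkyl benzoates), applied here twice in one molecule. No ring is closed and no stereocentre is formed; two aryl C–O bonds are made. The step needs oxygenation only at C2 of rings B and C: in each ring C6 carries the methyl group, so C2–H is the only C–H ortho to the carbonyl, and ring A has no ortho C–H at all. The diacetate on ring A and the trifluoroacetylation of the new phenols in the medium should keep all rings too electron-poor for undirected oxidation by the trivalent iodine reagent.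

Step 12
Reactants: 21 4-nitrobenzyl 4-[[4-[(3,4-diacetoxy-6-methoxy-2-methylbenzoyl)oxy]-2-hydroxy-6-methylbenzoyl]oxy]-2-hydroxy-6-methylbenzoate
Product: 22 4-nitrobenzyl 4-[[4-[(3,4-dihydroxy-6-methoxy-2-methylbenzoyl)oxy]-2-hydroxy-6-methylbenzoyl]oxy]-2-hydroxy-6-methylbenzoate
Conditions: N2H4·AcOH (2.2 equiv), DMF, 0 °C→rt, N2
Reagents that add atoms: none
Why: Hydrazinolysis should cleave the two unhindered aryl acetates far faster than the three benzoate carbonyls, each of which is flanked by two ortho substituents.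

Step 13
Reactants: 22 4-nitrobenzyl 4-[[4-[(3,4-dihydroxy-6-methoxy-2-methylbenzoyl)oxy]-2-hydroxy-6-methylbenzoyl]oxy]-2-hydroxy-6-methylbenzoate
Product: 24 4-[[4-[(3,4-dihydroxy-6-methoxy-2-methylbenzoyl)oxy]-2-hydroxy-6-methylbenzoyl]oxy]-2-hydroxy-6-methylbenzoic acid (CNP0222366.0), via 4-aminobenzyl ester 23 (not isolated)
Conditions: H2 (1 atm), 10% Pd/C, EtOAc/MeOH, rt; then 1 M HCl wash
Reagents that add atoms: none
Why: Hydrogenation of the nitro group and hydrogenolysis of the resulting 4-aminobenzyl ester 23 free the ring C carboxylic acid under neutral conditions that the depside esters and the catechol tolerate.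

**Compound list**

1 | 4-methoxy-2-methylphenol | COc1ccc(O)c(C)c1 | starting material
2 | 2-hydroxy-5-methoxy-3-methylbenzaldehyde | COc1cc(C)c(O)c(C=O)c1 | intermediate
3 | 2-hydroxy-5-methoxy-3-methylphenyl formate | COc1cc(C)c(O)c(OC=O)c1 | intermediate
4 | 5-methoxy-3-methylbenzene-1,2-diol | COc1cc(C)c(O)c(O)c1 | intermediate
5 | 1,2-bis(benzyloxy)-5-methoxy-3-methylbenzene | COc1cc(C)c(OCc2ccccc2)c(OCc2ccccc2)c1 | intermediate
6 | N-[[3,4-bis(benzyloxy)-6-methoxy-2-methylphenyl]methylidene]-N-methylmethanaminium chloride | COc1cc(OCc2ccccc2)c(OCc2ccccc2)c(C)c1C=[N+](C)C.[Cl-] | intermediate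
7 | 3,4-bis(benzyloxy)-6-methoxy-2-methylbenzaldehyde | COc1cc(OCc2ccccc2)c(OCc2ccccc2)c(C)c1C=O | intermediate
8 | 3,4-bis(benzyloxy)-6-methoxy-2-methylbenzoic acid | COc1cc(OCc2ccccc2)c(OCc2ccccc2)c(C)c1C(=O)O | intermediate
9 | 3,4-dihydroxy-6-methoxy-2-methylbenzoic acid | COc1cc(O)c(O)c(C)c1C(=O)O | intermediate
10 | acetic 3,4-diacetoxy-6-methoxy-2-methylbenzoic anhydride | COc1cc(OC(C)=O)c(OC(C)=O)c(C)c1C(=O)OC(C)=O | intermediate
11 | 3,4-diacetoxy-6-methoxy-2-methylbenzoic acid | COc1cc(OC(C)=O)c(OC(C)=O)c(C)c1C(=O)O | intermediate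
12 | 4-hydroxy-2-methylbenzoic acid | Cc1cc(O)ccc1C(=O)O | starting material
13 | 4-nitrobenzyl 4-hydroxy-2-methylbenzoate | Cc1cc(O)ccc1C(=O)OCc1ccc([N+](=O)[O-])cc1 | intermediate
14 | 3,4-diacetoxy-6-methoxy-2-methylbenzoic trifluoroacetic anhydride | COc1cc(OC(C)=O)c(OC(C)=O)c(C)c1C(=O)OC(=O)C(F)(F)F | intermediate
15 | 4-nitrobenzyl 4-[(3,4-diacetoxy-6-methoxy-2-methylbenzoyl)oxy]-2-methylbenzoate | COc1cc(OC(C)=O)c(OC(C)=O)c(C)c1C(=O)Oc1ccc(C(=O)OCc2ccc([N+](=O)[O-])cc2)c(C)c1 | intermediate
16 | 4-aminobenzyl 4-[(3,4-diacetoxy-6-methoxy-2-methylbenzoyl)oxy]-2-methylbenzoate | COc1cc(OC(C)=O)c(OC(C)=O)c(C)c1C(=O)Oc1ccc(C(=O)OCc2ccc(N)cc2)c(C)c1 | intermediate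
17 | 4-[(3,4-diacetoxy-6-methoxy-2-methylbenzoyl)oxy]-2-methylbenzoic acid | COc1cc(OC(C)=O)c(OC(C)=O)c(C)c1C(=O)Oc1ccc(C(=O)O)c(C)c1 | intermediate
18 | 4-[(3,4-diacetoxy-6-methoxy-2-methylbenzoyl)oxy]-2-methylbenzoyl chloride | COc1cc(OC(C)=O)c(OC(C)=O)c(C)c1C(=O)Oc1ccc(C(=O)Cl)c(C)c1 | intermediate
19 | 4-nitrobenzyl 4-[[4-[(3,4-diacetoxy-6-methoxy-2-methylbenzoyl)oxy]-2-methylbenzoyl]oxy]-2-methylbenzoate (bis-deoxy tridepside) | COc1cc(OC(C)=O)c(OC(C)=O)c(C)c1C(=O)Oc1ccc(C(=O)Oc2ccc(C(=O)OCc3ccc([N+](=O)[O-])cc3)c(C)c2)c(C)c1 | intermediate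
20 | bis(trifluoroacetate) of 21 at the C2 oxygens of rings B and C | COc1cc(OC(C)=O)c(OC(C)=O)c(C)c1C(=O)Oc1cc(C)c(C(=O)Oc2cc(C)c(C(=O)OCc3ccc([N+](=O)[O-])cc3)c(OC(=O)C(F)(F)F)c2)c(OC(=O)C(F)(F)F)c1 | intermediate
21 | 4-nitrobenzyl 4-[[4-[(3,4-diacetoxy-6-methoxy-2-methylbenzoyl)oxy]-2-hydroxy-6-methylbenzoyl]oxy]-2-hydroxy-6-methylbenzoate | COc1cc(OC(C)=O)c(OC(C)=O)c(C)c1C(=O)Oc1cc(C)c(C(=O)Oc2cc(C)c(C(=O)OCc3ccc([N+](=O)[O-])cc3)c(O)c2)c(O)c1 | intermediate
22 | 4-nitrobenzyl 4-[[4-[(3,4-dihydroxy-6-methoxy-2-methylbenzoyl)oxy]-2-hydroxy-6-methylbenzoyl]oxy]-2-hydroxy-6-methylbenzoate | COc1cc(O)c(O)c(C)c1C(=O)Oc1cc(C)c(C(=O)Oc2cc(C)c(C(=O)OCc3ccc([N+](=O)[O-])cc3)c(O)c2)c(O)c1 | intermediate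
23 | 4-aminobenzyl 4-[[4-[(3,4-dihydroxy-6-methoxy-2-methylbenzoyl)oxy]-2-hydroxy-6-methylbenzoyl]oxy]-2-hydroxy-6-methylbenzoate | COc1cc(O)c(O)c(C)c1C(=O)Oc1cc(C)c(C(=O)Oc2cc(C)c(C(=O)OCc3ccc(N)cc3)c(O)c2)c(O)c1 | intermediate
24 | 4-[[4-[(3,4-dihydroxy-6-methoxy-2-methylbenzoyl)oxy]-2-hydroxy-6-methylbenzoyl]oxy]-2-hydroxy-6-methylbenzoic acid | COc1cc(O)c(O)c(C)c1C(=O)Oc1cc(C)c(C(=O)Oc2cc(C)c(C(=O)O)c(O)c2)c(O)c1 | target

**Step count and risks**

Total steps: 13. Longest linear sequence: 12 (steps 1–6, then 8–13); step 7 is the only side branch.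

Steps most likely to fail:

1. Step 11. Several processes could defeat it:
   - the aryl ester and nitrobenzyl ester carbonyls may bind ruthenium too weakly, so that one or both C–H bonds stay unreacted;
   - the acyloxy carbonyls may steer the metal to C3 or C5 of rings B and C through six-membered ruthenacycles;
   - hot TFA/TFAA may cleave a depside bond or exchange the acetates;
   - the iodine reagent may oxidise ring A without direction.

   The fallback uses classical depside chemistry with the oxygens in place from the start. It sets out from compound 11. Commercial 2,4-dihydroxy-6-methylbenzoic acid is alkylated with 4-nitrobenzyl bromide and KHCO3 in DMF to 4-nitrobenzyl 2,4-dihydroxy-6-methylbenzoate F1. Acid 11 and F1 are joined with (CF3CO)2O in toluene at the free 4-OH (the 2-OH is chelated to the ester) to give 4-nitrobenzyl 4-[(3,4-diacetoxy-6-methoxy-2-methylbenzoyl)oxy]-2-hydroxy-6-methylbenzoate F2. Hydrogenation over 10% Pd/C gives 4-[(3,4-diacetoxy-6-methoxy-2-methylbenzoyl)oxy]-2-hydroxy-6-methylbenzoic acid F3. N,N'-Dicyclohexylcarbodiimide in toluene then couples F3 with a second portion of F1 at its 4-OH, and the route is rejoined at compound 21.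

2. Step 4. Site selectivity may be poor, with formylation at C6 between the methoxy and benzyloxy groups, or HCl may remove a benzyl group. The fallback changes the control element from steric balance to ring fusion. It sets out from compound 4. Dichlorodiphenylmethane at 160 °C gives 6-methoxy-4-methyl-2,2-diphenyl-1,3-benzodioxole F4. Vilsmeier–Haack formylation (POCl3, DMF) should occur only at the benzodioxole position remote from the ring oxygens, as in the formylation of 5-methoxy-1,3-benzodioxole, to give 6-methoxy-4-methyl-2,2-diphenyl-1,3-benzodioxole-5-carbaldehyde F5. Pinnick oxidation gives 6-methoxy-4-methyl-2,2-diphenyl-1,3-benzodioxole-5-carboxylic acid F6. Hydrogenolysis of the diphenylmethylene ketal over 10% Pd/C returns to the route at compound 9, which is acetylated as in step 6.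

3. Step 12. Hydrazine may also cleave a depside bond or the nitrobenzyl ester, or the freed catechol may oxidise in air in the basic medium. The fallback reverses the end game and replaces nucleophilic by acid-catalysed deacylation. It sets out from compound 21. Hydrogenation over 10% Pd/C first removes the nitrobenzyl ester to give 4-[[4-[(3,4-diacetoxy-6-methoxy-2-methylbenzoyl)oxy]-2-hydroxy-6-methylbenzoyl]oxy]-2-hydroxy-6-methylbenzoic acid F7. HCl in MeOH (from AcCl) at 0 °C→rt then transesterifies the two unhindered acetates, while the doubly ortho-substituted benzoate carbonyls and the hindered carboxylic acid resist acid-catalysed acyl substitution. The route is rejoined at compound 24.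

**Further compounds**

F1 | step 11 | 4-nitrobenzyl 2,4-dihydroxy-6-methylbenzoate | Cc1cc(O)cc(O)c1C(=O)OCc1ccc([N+](=O)[O-])cc1
F2 | step 11 | 4-nitrobenzyl 4-[(3,4-diacetoxy-6-methoxy-2-methylbenzoyl)oxy]-2-hydroxy-6-methylbenzoate | COc1cc(OC(C)=O)c(OC(C)=O)c(C)c1C(=O)Oc1cc(C)c(C(=O)OCc2ccc([N+](=O)[O-])cc2)c(O)c1
F3 | step 11 | 4-[(3,4-diacetoxy-6-methoxy-2-methylbenzoyl)oxy]-2-hydroxy-6-methylbenzoic acid | COc1cc(OC(C)=O)c(OC(C)=O)c(C)c1C(=O)Oc1cc(C)c(C(=O)O)c(O)c1
F4 | step 4 | 6-methoxy-4-methyl-2,2-diphenyl-1,3-benzodioxole | COc1cc(C)c2c(c1)OC(c1ccccc1)(c1ccccc1)O2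
F5 | step 4 | 6-methoxy-4-methyl-2,2-diphenyl-1,3-benzodioxole-5-carbaldehyde | COc1cc2c(c(C)c1C=O)OC(c1ccccc1)(c1ccccc1)O2
F6 | step 4 | 6-methoxy-4-methyl-2,2-diphenyl-1,3-benzodioxole-5-carboxylic acid | COc1cc2c(c(C)c1C(=O)O)OC(c1ccccc1)(c1ccccc1)O2
F7 | step 12 | 4-[[4-[(3,4-diacetoxy-6-methoxy-2-methylbenzoyl)oxy]-2-hydroxy-6-methylbenzoyl]oxy]-2-hydroxy-6-methylbenzoic acid | COc1cc(OC(C)=O)c(OC(C)=O)c(C)c1C(=O)Oc1cc(C)c(C(=O)Oc2cc(C)c(C(=O)O)c(O)c2)c(O)c1
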